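At 120 min the green run has 33.0 % of its substrate left and the grey run 31.0 %, although grey was charged 1.50 times as much, so within the scatter of these readings I take the rate to go with the substrate present, first order. So I work with the fraction left, not the fraction made.

| flask | substrate | reagent | free catalyst | remark |
|---|---|---|---|---|
| green | 0.10 M | 0.36 M | 1 mM | run made earlier |
| grey | 0.15 M | 0.36 M | 1 mM | run made earlier |
| blue | 0.20 M | 0.36 M | 0.50 mM | run made earlier |
| flask | 0.20 M | 0.360 M | 1.0 mM |  |

- green (time / min: target / %): 15.0: 16; 40.0: 38; 80.0: 57; 120: 67
- grey (time / min: target / %): 10.0: 13; 20.0: 25; 50.0: 43; 120: 69
- blue (time / min: target / %): 30.0: 20; 60.0: 31; 90.0: 41; 120: 50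

(readings scatter by 2 percentage points)

- steps thought possible: reagent + catalyst intermediate A -> catalyst intermediate B; free catalyst <-> dormant form; 2 free catalyst -> spent catalyst; catalyst intermediate B -> free catalyst + target; substrate + free catalyst -> catalyst intermediate A
- no earlier run changes the charge of reagent; that part of a forecast is a guess

1. apparent order in free catalyst when 5.0 % of the substrate are converted (percent change of the rate of making target for one percent more free catalyst charged)
2. apparent order in reagent when 5.0 % of the substrate are converted (percent change of the rate of making target for one percent more reagent charged)
3. factor on the rate of making target when 5.0 % of the substrate are converted if free catalyst is charged twice over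

s = ln(fraction left at the start of a stretch / fraction left at its end) / length of the stretch

From the start to 20.0 min the grey run gives 0.0144 min⁻¹; that number is s, the natural logarithm of the fraction of substrate left, lost per minute, the pseudo-first-order constant.

Here is the puzzle: a first-order constant should stay put, yet from 50.0 min to 120 min the grey run gives 0.00870 min⁻¹, less than early on. Both hold if s follows the working catalyst, which fades with the clock while the substrate charge leaves s alone. That is how I read it.

The blue run, with 0.50 mM of free catalyst, gives 0.00744 min⁻¹ over its first 30.0 min. The blue run differs from the grey run in its substrate charge and in the stretch read as well, but taking s as unmoved by the charge I read a factor of 1.93 for catalyst doubled, an order of 0.951. For the flask at 5.0 % conversion: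

rate = s · c(substrate) · fraction left = 0.164 M h⁻¹

By s that conversion comes at 3.56 min, before any reading, so this is an extrapolation. For reagent I can only guess a small order.

The forecast, which agrees with me on catalyst, says 0.95 for the order in free catalyst, 0.12 for the order in reagent and 1.93 for the factor, holding that “any second-order loss scarcely changes the order”.

The flask gives an order of 1.2 in free catalyst, 7.2 × 10⁻⁴ in reagent and a factor of 2.73.

reagent + catalyst intermediate A → catalyst intermediate B (k = 11000 M⁻¹ min⁻¹); free catalyst ⇌ dormant form (K = 2.00, k = 1.00 min⁻¹); 2 free catalyst → spent catalyst (k = 50.0 M⁻¹ min⁻¹); catalyst intermediate B → free catalyst + target (k = 43.0 min⁻¹); substrate + free catalyst → catalyst intermediate A (k = 46.0 M⁻¹ min⁻¹) Free catalyst and dormant form relax, by that step alone, with a half-life of 0.462 min, shorter than the 2.52 min this flask takes to reach 5.0 % conversion. At that conversion s, read from the grey run, gives a rate of 0.164 M h⁻¹ and the flask has 0.162 M h⁻¹. In a flask otherwise the same but charged with free catalyst twice over, s at that conversion comes to 0.0393 min⁻¹.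

The runs stem from a simulated flask with constants of no real substance.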